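**Retrosynthetic overview**

1. The three esters go on last. The butenolide comes from a C8 ketone and C7 carbinol by esterification with a phosphonopropionic acid and intramolecular Horner–Wadsworth–Emmons olefination.
2. The ten-membered ring is never closed directly. It arises by Claisen ring contraction of a methylenated twelve-membered macrolactone (C8 acyl on the C12 oxygen), which forms C9–C10, the C11=C12 alkene and the C8 ketone, and transfers chirality from C12 to C10.
3. The seco acid carries a C2–C8 chain made by methyl ketone enolate alkylation (C3–C4) with a (Z)-allylic bromide from (R)-solketal (C7 from the pool, C5=C6 by Still–Gennari olefination); C2 is set by CBS reduction.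
4. The ring A centres C14, C13 and C12 are relayed from quaternary C1 through a 2,4-dienone (Luche reduction, hydroxyl-directed epoxidation, Ti-mediated epoxide opening); C1 comes from an auxiliary-controlled Birch reductive methylation of a 2-methoxy-5-methylbenzamide.
5. Ring order: ring A (by dearomatisation), then the twelve-membered lactone, then the ten-membered carbocycle, then the butenolide.

Positions are given in briarane numbering (C1–C20); TBS = tert-butyldimethylsilyl.

Assumption: the Birch alkylation follows the chelated potassium enolate model (iodomethane enters anti to the methoxymethyl arm), so the (R)-auxiliary is taken to give the C1 configuration drawn; if the sense were opposite, the (S)-auxiliary would be used.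

**Route**

Step 1
Reactants: 1 (R)-solketal; 2 ethyl 2-[bis(2,2,2-trifluoroethoxy)phosphoryl]propanoate
Product: 4 ethyl (Z)-3-[(4R)-2,2-dimethyl-1,3-dioxolan-4-yl]-2-methylprop-2-enoate, via (S)-glyceraldehyde acetonide 3 (not isolated)
Conditions: IBX (2-iodoxybenzoic acid), EtOAc, 75 °C, filter; then 2, KN(SiMe3)2, 18-crown-6, THF, −78 °C
Reagents that add atoms: none
Why: IBX oxidation gives the labile aldehyde, which is trapped at once in a Still–Gennari olefination whose kinetic control gives the (Z)-trisubstituted enoate (the future C5=C6), while C7 is taken unchanged from the chiral pool.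

Step 2
Reactants: 4 ethyl (Z)-3-[(4R)-2,2-dimethyl-1,3-dioxolan-4-yl]-2-methylprop-2-enoate
Product: 5 (Z)-3-[(4R)-2,2-dimethyl-1,3-dioxolan-4-yl]-2-methylprop-2-en-1-ol
Conditions: iBu2AlH, CH2Cl2, −78 °C
Reagents that add atoms: none
Why: 1,2-reduction of the enoate by the aluminium hydride gives the allylic alcohol and leaves the Z geometry, the acetonide and the stereocentre untouched (ester reduction).

Step 3
Reactants: 5 (Z)-3-[(4R)-2,2-dimethyl-1,3-dioxolan-4-yl]-2-methylprop-2-en-1-ol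
Product: 6 (4R)-4-[(Z)-3-bromo-2-methylprop-1-enyl]-2,2-dimethyl-1,3-dioxolane
Conditions: CBr4, PPh3, CH2Cl2, 0 °C
Reagents that add atoms: tetrabromomethane BrC(Br)(Br)Br
Why: The Appel reaction converts the primary allylic alcohol into the bromide under neutral conditions without allylic transposition or loss of the Z geometry.

Step 4
Reactants: 7 2-methoxy-5-methylbenzoic acid; 8 (R)-2-(methoxymethyl)pyrrolidine
Product: 10 (2-methoxy-5-methylphenyl)[(2R)-2-(methoxymethyl)pyrrolidin-1-yl]methanone, via acid chloride 9 (not isolated)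
Conditions: (COCl)2, N,N-dimethylformamide (cat.), CH2Cl2, 0 → 23 °C; then 8, Et3N, CH2Cl2, 0 °C
Reagents that add atoms: none
Why: Acid chloride formation and N-acylation of the secondary amine (amide synthesis) attach the chiral auxiliary; no stereocentre is formed.

Step 5
Reactants: 10 (2-methoxy-5-methylphenyl)[(2R)-2-(methoxymethyl)pyrrolidin-1-yl]methanone
Product: 12 [(1S)-2-methoxy-1,5-dimethylcyclohexa-2,5-dien-1-yl][(2R)-2-(methoxymethyl)pyrrolidin-1-yl]methanone, via potassium amide enolate 11 (not isolated)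
Conditions: K, t-BuOH (1 equiv), NH3–THF, −78 °C; then MeI, −78 °C
Reagents that add atoms: iodomethane CI
Why: In this Schultz asymmetric Birch reduction–alkylation the arene is reduced to a chelated potassium amide enolate and iodomethane attacks C1 anti to the methoxymethyl arm, which sets quaternary C1 and leaves the enol ether at C14 and the methyl-bearing alkene at C10=C11.

Step 6
Reactants: 12 [(1S)-2-methoxy-1,5-dimethylcyclohexa-2,5-dien-1-yl][(2R)-2-(methoxymethyl)pyrrolidin-1-yl]methanone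
Product: 14 1-[(1S)-2-methoxy-1,5-dimethylcyclohexa-2,5-dien-1-yl]ethanone, via lithium carbinolamine alkoxide 13 (not isolated)
Conditions: MeLi, THF, −78 → 0 °C; aq. NH4Cl
Reagents that add atoms: methyllithium [Li]C
Why: MeLi adds only once to the tertiary amide because the lithium carbinolamine alkoxide, chelated by the methoxymethyl ether, survives until the quench (nucleophilic acyl substitution, Weinreb-type behaviour), then collapses to the methyl ketone (C2, C3) and releases the auxiliary.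

Step 7
Reactants: 14 1-[(1S)-2-methoxy-1,5-dimethylcyclohexa-2,5-dien-1-yl]ethanone; 6 (4R)-4-[(Z)-3-bromo-2-methylprop-1-enyl]-2,2-dimethyl-1,3-dioxolane
Product: 16 (Z)-5-[(4R)-2,2-dimethyl-1,3-dioxolan-4-yl]-1-[(1S)-2-methoxy-1,5-dimethylcyclohexa-2,5-dien-1-yl]-4-methylpent-4-en-1-one, via lithium enolate 15 (not isolated)
Conditions: LiN(iPr)2, THF, −78 °C; then 6, DMPU, −78 → −30 °C
Reagents that add atoms: none
Why: Kinetic lithium enolate alkylation (SN2) at the only enolisable carbon (C3) with the reactive allylic bromide forms C3–C4 with the Z alkene retained; no stereocentre is formed.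

Step 8
Reactants: 16 (Z)-5-[(4R)-2,2-dimethyl-1,3-dioxolan-4-yl]-1-[(1S)-2-methoxy-1,5-dimethylcyclohexa-2,5-dien-1-yl]-4-methylpent-4-en-1-one
Product: 17 (1S,4Z)-5-[(4R)-2,2-dimethyl-1,3-dioxolan-4-yl]-1-[(1R)-2-methoxy-1,5-dimethylcyclohexa-2,5-dien-1-yl]-4-methylpent-4-en-1-ol
Conditions: (R)-Me-CBS oxazaborolidine [(3aR)-1-methyl-3,3-diphenyltetrahydro-1H,3H-pyrrolo[1,2-c][1,3,2]oxazaborole] (20 mol %), catecholborane, toluene, −78 °C
Reagents that add atoms: none
Why: In this Corey–Bakshi–Shibata reduction quaternary C1 is the large and C3H2 the small ketone substituent, so the (R)-catalyst delivers hydride to give the (S)-carbinol at C2 under reagent control.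

Step 9
Reactants: 17 (1S,4Z)-5-[(4R)-2,2-dimethyl-1,3-dioxolan-4-yl]-1-[(1R)-2-methoxy-1,5-dimethylcyclohexa-2,5-dien-1-yl]-4-methylpent-4-en-1-ol
Product: 18 (2R)-2,4-dimethyl-2-[(1S,4Z,6R)-1,6,7-trihydroxy-4-methylhept-4-enyl]cyclohex-3-en-1-one
Conditions: AcOH–H2O–THF (3:1:1), 45 °C
Reagents that add atoms: water O
Why: Mild acid hydrolysis cleaves the methyl enol ether to the C14 ketone (the C10=C11 alkene cannot move into conjugation past quaternary C1) and the terminal acetonide to the 7,8-diol in one operation.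

Step 10
Reactants: 18 (2R)-2,4-dimethyl-2-[(1S,4Z,6R)-1,6,7-trihydroxy-4-methylhept-4-enyl]cyclohex-3-en-1-one
Product: 19 (2R)-2,4-dimethyl-2-[(1S,4Z,6R)-1,6,7-tris(TBS-oxy)-4-methylhept-4-enyl]cyclohex-3-en-1-one
Conditions: TBSOTf, 2,6-lutidine, CH2Cl2, −78 → 0 °C
Reagents that add atoms: tert-butyldimethylsilyl trifluoromethanesulfonate CC(C)(C)[Si](C)(C)OS(=O)(=O)C(F)(F)F
Why: Silyl triflate silylation protects all three hydroxyls, including the neopentyl C2 hydroxyl, and removes the retro-aldol liability of the β-hydroxy ketone.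

Step 11
Reactants: 19 (2R)-2,4-dimethyl-2-[(1S,4Z,6R)-1,6,7-tris(TBS-oxy)-4-methylhept-4-enyl]cyclohex-3-en-1-one
Product: 21 (6R)-4,6-dimethyl-6-[(1S,4Z,6R)-1,6,7-tris(TBS-oxy)-4-methylhept-4-enyl]cyclohexa-2,4-dien-1-one, via trimethylsilyl enol ether 20 (not isolated)
Conditions: LiN(iPr)2, Me3SiCl, THF, −78 °C; then Pd(OAc)2, MeCN, 23 °C
Reagents that add atoms: none
Why: In this Saegusa–Ito oxidation the ketone can enolise only toward C13, and Pd(OAc)2 dehydrosilylation of the silyl enol ether gives the linear 2,4-dienone conjugated with the C10=C11 alkene.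

Step 12
Reactants: 21 (6R)-4,6-dimethyl-6-[(1S,4Z,6R)-1,6,7-tris(TBS-oxy)-4-methylhept-4-enyl]cyclohexa-2,4-dien-1-one
Product: 22 ring A dienol (C14 hydroxyl cis to the C1 side chain)
Conditions: NaBH4, CeCl3·7H2O, MeOH, −78 °C
Reagents that add atoms: none
Why: In this Luche 1,2-reduction hydride approaches the nearly planar dienone from the face of the small C1 methyl, anti to the bulky silyloxyalkyl chain, so the C14 hydroxyl ends up cis to the C2 chain as in the target.

Step 13
Reactants: 22 ring A dienol (C14 hydroxyl cis to the C1 side chain)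
Product: 23 12,13-epoxy alcohol (epoxide cis to the C14 hydroxyl)
Conditions: VO(acac)2 [vanadyl bis(acetylacetonate)] (5 mol %), t-BuOOH, CH2Cl2, 0 °C
Reagents that add atoms: tert-butyl hydroperoxide CC(C)(C)OO
Why: Vanadium-catalysed hydroxyl-directed epoxidation oxidises only the allylic C12=C13 alkene and delivers oxygen syn to the C14 hydroxyl, which fixes C13.

Step 14
Reactants: 23 12,13-epoxy alcohol (epoxide cis to the C14 hydroxyl)
Product: 24 C12 benzoate 13,14-cis-diol (C12 oxygen trans to the C13 oxygen)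
Conditions: Ti(OiPr)4, PhCO2H, CH2Cl2, 23 °C
Reagents that add atoms: benzoic acid OC(=O)c1ccccc1
Why: In this Ti(OiPr)4-mediated C3-selective opening of a 2,3-epoxy alcohol, benzoate attacks the allylic C12 with inversion, which leaves the 13,14-cis-diol and places the C12 oxygen on the face anti to the C2 chain.

Step 15
Reactants: 24 C12 benzoate 13,14-cis-diol
Product: 25 C12 benzoate 13,14-acetonide
Conditions: Me2C(OMe)2, pyridinium p-toluenesulfonate (cat.), CH2Cl2, 23 °C
Reagents that add atoms: 2,2-dimethoxypropane COC(C)(C)OC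
Why: Acid-catalysed transketalisation protects the cis-13,14-diol as the five-membered acetonide.

Step 16
Reactants: 25 C12 benzoate 13,14-acetonide
Product: 26 C8 primary alcohol (C2 and C7 silyl ethers kept)
Conditions: HF·pyridine, pyridine, THF, 0 °C
Reagents that add atoms: none
Why: Buffered HF·pyridine removes the unhindered primary silyl ether much faster than the two secondary ones (selective desilylation).

Step 17
Reactants: 26 C8 primary alcohol
Product: 28 C8 carboxylic acid, via aldehyde 27 (not isolated)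
Conditions: TEMPO (2,2,6,6-tetramethylpiperidin-1-oxyl, 20 mol %), PhI(OAc)2, MeCN–pH 7 buffer, 23 °C
Reagents that add atoms: water O
Why: TEMPO/PhI(OAc)2 oxidation in wet acetonitrile takes the primary alcohol through the aldehyde hydrate to the acid without touching the alkenes or epimerising the α-silyloxy centre C7.

Step 18
Reactants: 28 C8 carboxylic acid
Product: 29 seco acid (C12 hydroxyl free)
Conditions: K2CO3, MeOH, 40 °C; then aq. HCl to pH 4
Reagents that add atoms: none
Why: Carbonate-mediated methanolysis (transesterification) removes the benzoate to free the C12 hydroxyl, while the carboxylate is inert and protects C7 from enolisation.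

Step 19
Reactants: 29 seco acid (C12 hydroxyl free)
Product: 31 twelve-membered macrolactone (C8 acyl on the C12 oxygen), via mixed anhydride 30 (not isolated)
Conditions: 2-methyl-6-nitrobenzoic anhydride, 4-(dimethylamino)pyridine, CH2Cl2, 23 °C, syringe-pump addition to 1 mM
Reagents that add atoms: none
Why: In this Shiina macrolactonisation the mixed anhydride acylates the C12 hydroxyl at high dilution to close a twelve-membered lactone, a much easier ring size than the ten-membered carbocycle; no stereocentre changes.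

Step 20
Reactants: 31 twelve-membered macrolactone
Product: 32 exocyclic enol ether (C8=C9H2 on the C12 oxygen)
Conditions: Ti(C5H5)2(CH3)2, toluene–THF, 70 °C, dark
Reagents that add atoms: dimethyltitanocene C[Ti](C)(C1C=CC=C1)C1C=CC=C1
Why: Petasis methylenation converts the lactone carbonyl, the only carbonyl present, into the exocyclic enol ether, which introduces C9 and creates an allyl vinyl ether.

Step 21
Reactants: 32 exocyclic enol ether
Product: 33 ten-membered C8 ketone (2,7-bis-TBS ether, 13,14-acetonide)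
Conditions: toluene, Et3N (1 vol %), sealed tube, 150 °C
Reagents that add atoms: none
Why: In this Claisen rearrangement used as a ring contraction, the [3,3] shift of the C9=C8–O–C12–C11=C10 array forms C9–C10 suprafacially on the face the C12 oxygen leaves, which sets C10 (C9 trans to C2) and delivers the ten-membered ring, the C11=C12 alkene and the C8 ketone at once.

Step 22
Reactants: 33 ten-membered C8 ketone
Product: 34 2,7-diol C8 ketone
Conditions: HF·pyridine, THF, 0 → 40 °C
Reagents that add atoms: none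
Why: Fluoride-mediated desilylation under mildly acidic conditions frees the C2 and C7 hydroxyls without epimerising the α-ketol or cleaving the acetonide.

Step 23
Reactants: 34 2,7-diol C8 ketone; 35 2-(diethoxyphosphoryl)propanoic acid
Product: 37 butenolide C2 alcohol (13,14-acetonide), via phosphonate ester 36 (not isolated)
Conditions: 35, N,N′-dicyclohexylcarbodiimide, 4-(dimethylamino)pyridine (cat.), CH2Cl2, 0 °C; then LiCl, iPr2NEt, MeCN, 23 °C
Reagents that add atoms: none
Why: Steglich esterification of the less hindered C7 α-ketol hydroxyl (the neopentyl C2 hydroxyl stays free) followed by intramolecular Horner–Wadsworth–Emmons olefination under Masamune–Roush conditions builds the tetrasubstituted butenolide with C7 retained.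

Step 24
Reactants: 37 butenolide C2 alcohol
Product: 38 C2 propionate 13,14-acetonide
Conditions: (EtCO)2O, 4-(dimethylamino)pyridine, Et3N, CH2Cl2, 40 °C
Reagents that add atoms: propanoic anhydride CCC(=O)OC(=O)CC
Why: Nucleophilic-catalyst acylation installs the propionate on the hindered C2 alcohol (esterification).

Step 25
Reactants: 38 C2 propionate 13,14-acetonide
Product: 39 C2 propionate 13,14-diol
Conditions: AcOH–H2O (4:1), 45 °C
Reagents that add atoms: none
Why: Aqueous acetic acid hydrolyses the acetonide (acetal hydrolysis) while the propionate and the butenolide survive.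

Step 26
Reactants: 39 C2 propionate 13,14-diol
Product: 40 CNP0180501.3
Conditions: Ac2O, 4-(dimethylamino)pyridine (cat.), pyridine, 23 °C
Reagents that add atoms: acetic anhydride CC(=O)OC(C)=O
Why: Acetylation of the cis-13,14-diol (esterification) gives the diacetate, which is the target.

**Compound list**

1 | (R)-solketal, [(4R)-2,2-dimethyl-1,3-dioxolan-4-yl]methanol | CC1(C)OC[C@@H](CO)O1 | starting material
2 | ethyl 2-[bis(2,2,2-trifluoroethoxy)phosphoryl]propanoate | CCOC(=O)C(C)P(=O)(OCC(F)(F)F)OCC(F)(F)F | starting material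
3 | (S)-2,2-dimethyl-1,3-dioxolane-4-carbaldehyde | CC1(C)OC[C@@H](C=O)O1 | intermediate
4 | ethyl (Z)-3-[(4R)-2,2-dimethyl-1,3-dioxolan-4-yl]-2-methylprop-2-enoate | CC1(C)OC[C@@H](/C=C(/C)C(=O)OCC)O1 | intermediate
5 | (Z)-3-[(4R)-2,2-dimethyl-1,3-dioxolan-4-yl]-2-methylprop-2-en-1-ol | CC1(C)OC[C@@H](/C=C(/C)CO)O1 | intermediate
6 | (4R)-4-[(Z)-3-bromo-2-methylprop-1-enyl]-2,2-dimethyl-1,3-dioxolane | CC1(C)OC[C@@H](/C=C(/C)CBr)O1 | intermediate
7 | 2-methoxy-5-methylbenzoic acid | COc1ccc(C)cc1C(=O)O | starting material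
8 | (R)-2-(methoxymethyl)pyrrolidine | COC[C@H]1CCCN1 | starting material
9 | 2-methoxy-5-methylbenzoyl chloride | COc1ccc(C)cc1C(Cl)=O | intermediate
10 | (2-methoxy-5-methylphenyl)[(2R)-2-(methoxymethyl)pyrrolidin-1-yl]methanone | COc1ccc(C)cc1C(=O)N2CCC[C@@H]2COC | intermediate
11 | potassium amide enolate of the 1,4-dihydro form of 10 | COC1=CCC(C)=CC1=C([O-])N2CCC[C@@H]2COC.[K+] | intermediate
12 | [(1S)-2-methoxy-1,5-dimethylcyclohexa-2,5-dien-1-yl][(2R)-2-(methoxymethyl)pyrrolidin-1-yl]methanone | COC1=CCC(C)=C[C@]1(C)C(=O)N2CCC[C@@H]2COC | intermediate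
13 | lithium carbinolamine alkoxide from MeLi addition to 12 | COC1=CCC(C)=C[C@]1(C)C(C)([O-])N2CCC[C@@H]2COC.[Li+] | intermediate
14 | 1-[(1S)-2-methoxy-1,5-dimethylcyclohexa-2,5-dien-1-yl]ethanone | COC1=CCC(C)=C[C@]1(C)C(C)=O | intermediate
15 | lithium enolate of 14 | COC1=CCC(C)=C[C@]1(C)C(=C)[O-].[Li+] | intermediate
16 | (Z)-5-[(4R)-2,2-dimethyl-1,3-dioxolan-4-yl]-1-[(1S)-2-methoxy-1,5-dimethylcyclohexa-2,5-dien-1-yl]-4-methylpent-4-en-1-one | COC1=CCC(C)=C[C@]1(C)C(=O)CC/C(C)=C\[C@@H]2COC(C)(C)O2 | intermediate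
17 | (1S,4Z)-5-[(4R)-2,2-dimethyl-1,3-dioxolan-4-yl]-1-[(1R)-2-methoxy-1,5-dimethylcyclohexa-2,5-dien-1-yl]-4-methylpent-4-en-1-ol | COC1=CCC(C)=C[C@]1(C)[C@@H](O)CC/C(C)=C\[C@@H]2COC(C)(C)O2 | intermediate
18 | (2R)-2,4-dimethyl-2-[(1S,4Z,6R)-1,6,7-trihydroxy-4-methylhept-4-enyl]cyclohex-3-en-1-one | O=C1CCC(C)=C[C@]1(C)[C@@H](O)CC/C(C)=C\[C@@H](O)CO | intermediate
19 | (2R)-2,4-dimethyl-2-[(1S,4Z,6R)-1,6,7-tris(tert-butyldimethylsilyloxy)-4-methylhept-4-enyl]cyclohex-3-en-1-one | O=C1CCC(C)=C[C@]1(C)[C@@H](O[Si](C)(C)C(C)(C)C)CC/C(C)=C\[C@@H](O[Si](C)(C)C(C)(C)C)CO[Si](C)(C)C(C)(C)C | intermediate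
20 | trimethylsilyl enol ether of 19 (C14 O-silyl, C13=C14) | C[Si](C)(C)OC1=CCC(C)=C[C@]1(C)[C@@H](O[Si](C)(C)C(C)(C)C)CC/C(C)=C\[C@@H](O[Si](C)(C)C(C)(C)C)CO[Si](C)(C)C(C)(C)C | intermediate
21 | (6R)-4,6-dimethyl-6-[(1S,4Z,6R)-1,6,7-tris(tert-butyldimethylsilyloxy)-4-methylhept-4-enyl]cyclohexa-2,4-dien-1-one | O=C1C=CC(C)=C[C@]1(C)[C@@H](O[Si](C)(C)C(C)(C)C)CC/C(C)=C\[C@@H](O[Si](C)(C)C(C)(C)C)CO[Si](C)(C)C(C)(C)C | intermediate
22 | ring A dienol: C14 alcohol of 21, hydroxyl cis to the C2–C8 chain on C1; side chain (2S,5Z,7R), tris-TBS | O[C@@H]1C=CC(C)=C[C@]1(C)[C@@H](O[Si](C)(C)C(C)(C)C)CC/C(C)=C\[C@@H](O[Si](C)(C)C(C)(C)C)CO[Si](C)(C)C(C)(C)C | intermediate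
23 | 12,13-epoxide of 22, epoxide cis to the C14 hydroxyl | O[C@@H]1[C@@H]2O[C@@H]2C(C)=C[C@]1(C)[C@@H](O[Si](C)(C)C(C)(C)C)CC/C(C)=C\[C@@H](O[Si](C)(C)C(C)(C)C)CO[Si](C)(C)C(C)(C)C | intermediate
24 | C12 benzoate 13,14-diol: 13-OH and 14-OH cis to each other and to the C2 chain, 12-OBz trans to 13-OH; C10=C11 alkene | O[C@@H]1[C@H](O)[C@@H](OC(=O)c2ccccc2)C(C)=C[C@]1(C)[C@@H](O[Si](C)(C)C(C)(C)C)CC/C(C)=C\[C@@H](O[Si](C)(C)C(C)(C)C)CO[Si](C)(C)C(C)(C)C | intermediate
25 | 13,14-acetonide of 24 | CC1(C)O[C@@H]2[C@H](O1)[C@@H](OC(=O)c3ccccc3)C(C)=C[C@]2(C)[C@@H](O[Si](C)(C)C(C)(C)C)CC/C(C)=C\[C@@H](O[Si](C)(C)C(C)(C)C)CO[Si](C)(C)C(C)(C)C | intermediate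
26 | C8 primary alcohol from 25 (C2 and C7 TBS ethers kept) | CC1(C)O[C@@H]2[C@H](O1)[C@@H](OC(=O)c3ccccc3)C(C)=C[C@]2(C)[C@@H](O[Si](C)(C)C(C)(C)C)CC/C(C)=C\[C@@H](O[Si](C)(C)C(C)(C)C)CO | intermediate
27 | C8 aldehyde from 26 | CC1(C)O[C@@H]2[C@H](O1)[C@@H](OC(=O)c3ccccc3)C(C)=C[C@]2(C)[C@@H](O[Si](C)(C)C(C)(C)C)CC/C(C)=C\[C@@H](O[Si](C)(C)C(C)(C)C)C=O | intermediate
28 | C8 carboxylic acid (C12 benzoate) | CC1(C)O[C@@H]2[C@H](O1)[C@@H](OC(=O)c3ccccc3)C(C)=C[C@]2(C)[C@@H](O[Si](C)(C)C(C)(C)C)CC/C(C)=C\[C@@H](O[Si](C)(C)C(C)(C)C)C(=O)O | intermediate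
29 | seco acid: C8 acid with free C12 hydroxyl | CC1(C)O[C@@H]2[C@H](O1)[C@@H](O)C(C)=C[C@]2(C)[C@@H](O[Si](C)(C)C(C)(C)C)CC/C(C)=C\[C@@H](O[Si](C)(C)C(C)(C)C)C(=O)O | intermediate
30 | mixed anhydride of 29 with 2-methyl-6-nitrobenzoic acid | CC1(C)O[C@@H]2[C@H](O1)[C@@H](O)C(C)=C[C@]2(C)[C@@H](O[Si](C)(C)C(C)(C)C)CC/C(C)=C\[C@@H](O[Si](C)(C)C(C)(C)C)C(=O)OC(=O)c3c(C)cccc3[N+](=O)[O-] | intermediate
31 | twelve-membered macrolactone (C8 carbonyl esterified to the C12 oxygen) | CC1(C)O[C@@H]2[C@H](O1)[C@@H]3C(C)=C[C@]2(C)[C@@H](O[Si](C)(C)C(C)(C)C)CC/C(C)=C\[C@@H](O[Si](C)(C)C(C)(C)C)C(=O)O3 | intermediate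
32 | exocyclic enol ether of 31 (C8=C9H2) | CC1(C)O[C@@H]2[C@H](O1)[C@@H]3C(C)=C[C@]2(C)[C@@H](O[Si](C)(C)C(C)(C)C)CC/C(C)=C\[C@@H](O[Si](C)(C)C(C)(C)C)C(=C)O3 | intermediate
33 | ten-membered C8 ketone: briarane bicycle, 2,7-bis-TBS ether, 13,14-acetonide, C5=C6 (Z), C11=C12 | CC(C)(C)[Si](C)(C)O[C@H]1CC/C(C)=C\[C@@H](O[Si](C)(C)C(C)(C)C)C(=O)C[C@@H]2C(C)=C[C@H]3OC(C)(C)O[C@H]3[C@@]12C | intermediate
34 | 2,7-diol C8 ketone | O[C@H]1CC/C(C)=C\[C@@H](O)C(=O)C[C@@H]2C(C)=C[C@H]3OC(C)(C)O[C@H]3[C@@]12C | intermediate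
35 | 2-(diethoxyphosphoryl)propanoic acid | CCOP(=O)(OCC)C(C)C(=O)O | starting material
36 | C7 2-(diethoxyphosphoryl)propanoate of 34 | O[C@H]1CC/C(C)=C\[C@@H](OC(=O)C(C)P(=O)(OCC)OCC)C(=O)C[C@@H]2C(C)=C[C@H]3OC(C)(C)O[C@H]3[C@@]12C | intermediate
37 | butenolide C2 alcohol, 13,14-acetonide | O[C@H]1CC/C(C)=C\[C@H]2OC(=O)C(C)=C2C[C@@H]2C(C)=C[C@H]3OC(C)(C)O[C@H]3[C@@]12C | intermediate
38 | C2 propionate, 13,14-acetonide | CCC(=O)O[C@H]1CC/C(C)=C\[C@H]2OC(=O)C(C)=C2C[C@@H]2C(C)=C[C@H]3OC(C)(C)O[C@H]3[C@@]12C | intermediate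
39 | C2 propionate, 13,14-diol | CCC(=O)O[C@H]1CC/C(C)=C\[C@H]2OC(=O)C(C)=C2C[C@@H]2C(C)=C[C@@H](O)[C@@H](O)[C@@]12C | intermediate
40 | CNP0180501.3 | CCC(=O)O[C@H]1CC/C(C)=C\[C@H]2OC(=O)C(C)=C2C[C@@H]2C(C)=C[C@@H](OC(C)=O)[C@@H](OC(C)=O)[C@@]12C | target

**Step count**

Total steps: 26. Longest linear sequence: 23 steps (steps 4–26, from 7); steps 1–3 make the side-chain bromide 6.

**Three steps most likely to fail**

Step 21 (Claisen ring contraction). The enol ether 32 may hydrolyse, or the bridged transition state may be too strained. The fallback sets out from 29 and comes back at 33, making the C9–C10 bond by an ionic, palladium-mediated route instead of a thermal sigmatropic shift. Seco acid 29 is condensed with Meldrum's acid (N,N′-dicyclohexylcarbodiimide, 4-(dimethylamino)pyridine, CH2Cl2) to the acyl Meldrum's acid F1. Heating F1 at high dilution (toluene, 110 °C) releases an acylketene that the C12 hydroxyl captures, giving the fourteen-membered β-keto lactone F2. Pd(PPh3)4 in THF then ionises the allylic C12–O bond, carbon dioxide is lost, and the tethered ketone enolate attacks C10 on the face the carboxylate left (Tsuji decarboxylative allylation), which gives 33.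

Step 19 (macrolactonisation). Acylation of the hindered C12 hydroxyl in a bridged ring may lose to oligomerisation or C7 epimerisation. The fallback sets out from 23 and comes back at 31, closing the lactone by C–O bond formation at carbon instead of acyl activation. Selective HF·pyridine cleavage of the primary silyl ether of 23 gives the epoxy alcohol with free C8 hydroxyl F3. TEMPO/PhI(OAc)2 oxidation gives the epoxy acid F4. Ti(OiPr)4 at high dilution then lets the carboxylate open the allylic epoxide at C12 with inversion to give the macrolactone 13,14-diol F5, and acetonide formation (2,2-dimethoxypropane, pyridinium p-toluenesulfonate) returns to 31.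

Step 6 (MeLi on the hindered amide). The amide may resist addition. The fallback sets out from 12 and comes back at 14, replacing acyl substitution by reductive cleavage and redox adjustment. LiNH2BH3 reduces 12 to the neopentyl primary alcohol F6 with release of the auxiliary. Dess–Martin oxidation gives the aldehyde F7, MeMgBr gives the secondary carbinol F8, and a second Dess–Martin oxidation gives 14.

Further compounds
F1 | step 21 | acyl Meldrum's acid of seco acid 29 | CC1(C)O[C@@H]2[C@H](O1)[C@@H](O)C(C)=C[C@]2(C)[C@@H](O[Si](C)(C)C(C)(C)C)CC/C(C)=C\[C@@H](O[Si](C)(C)C(C)(C)C)C(=O)C3C(=O)OC(C)(C)OC3=O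
F2 | step 21 | fourteen-membered β-keto lactone (C8 ketone, C9H2, ester on the C12 oxygen) | CC1(C)O[C@@H]2[C@H](O1)[C@@H]3C(C)=C[C@]2(C)[C@@H](O[Si](C)(C)C(C)(C)C)CC/C(C)=C\[C@@H](O[Si](C)(C)C(C)(C)C)C(=O)CC(=O)O3
F3 | step 19 | epoxy alcohol with free C8 hydroxyl (C2 and C7 TBS ethers) | O[C@@H]1[C@@H]2O[C@@H]2C(C)=C[C@]1(C)[C@@H](O[Si](C)(C)C(C)(C)C)CC/C(C)=C\[C@@H](O[Si](C)(C)C(C)(C)C)CO
F4 | step 19 | epoxy acid (C8 carboxylic acid) | O[C@@H]1[C@@H]2O[C@@H]2C(C)=C[C@]1(C)[C@@H](O[Si](C)(C)C(C)(C)C)CC/C(C)=C\[C@@H](O[Si](C)(C)C(C)(C)C)C(=O)O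
F5 | step 19 | macrolactone 13,14-diol | O[C@@H]1[C@H](O)[C@@H]2C(C)=C[C@]1(C)[C@@H](O[Si](C)(C)C(C)(C)C)CC/C(C)=C\[C@@H](O[Si](C)(C)C(C)(C)C)C(=O)O2
F6 | step 6 | [(1R)-2-methoxy-1,5-dimethylcyclohexa-2,5-dien-1-yl]methanol | COC1=CCC(C)=C[C@]1(C)CO
F7 | step 6 | (1S)-2-methoxy-1,5-dimethylcyclohexa-2,5-diene-1-carbaldehyde | COC1=CCC(C)=C[C@]1(C)C=O
F8 | step 6 | 1-[(1R)-2-methoxy-1,5-dimethylcyclohexa-2,5-dien-1-yl]ethanol (both carbinol epimers) | COC1=CCC(C)=C[C@]1(C)C(C)O
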